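**Plan**

- Retrosynthesis: the two O-benzyl bonds are cut first. Then, in one flask, O1–C2 of ring C, the bond from the bridge CH2 to pyrone C3, and the bond from C3 of ring C to a temporary tert-butyl ester. Further back: C2=C3 (Knoevenagel), C3–C4 (Claisen), C8–CH2 (ortho-formylation), and the lactone C–O and one acyl C–C bond of the pyrone.
- Enabling feature: O1 sits on C8a of ring A, ortho to C8, which carries the bridge CH2, so O1–C8a=C8–CH2 is a latent ortho-quinone methide. Pyrone C3, between the lactone carbonyl and the C4 enol, is its carbon nucleophile, and C2 of ring C lies β to the C4 ketone, so the phenol released on capture can close ring C.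
- Forward: pyrone 4 in two steps. Ring A from methyl 2,4,6-trihydroxybenzoate by benzylation, ortho-formylation, reduction and acetonide formation (a temporary ring tying O1 to the bridge carbon). Claisen and Knoevenagel reactions then attach C4–C3–C2 and ring B, with a tert-butyl ester at C3 as activating group.
- Key flask: a chiral phosphoric acid opens the acetonide to the quinone methide, the pyrone adds, O1 closes ring C; acid then removes the ester; hydrogenolysis frees O5 and O7.
- Stereochemistry: the only stereocentre, C2 (S), is set in the ring closure by the chiral phosphoric acid. The bridge position (C8, not C6) follows from O1 being the only ring A oxygen that is released.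

Key step: step 9

Assumption: 13 is carried forward as its E/Z mixture, and the enantiomer of the phosphoric acid is chosen so that the (2S) product is formed.

**Route**

Step 1
Reactants: 1 methyl 3-oxopentanoate; 2 N-methoxy-N-methylpropanamide
Product: 3 methyl 4-methyl-3,5-dioxoheptanoate
Conditions: LiN(iPr)2 (2.2 equiv), THF, −78 → 0 °C; then 2, −78 → 0 °C; aq. NH4Cl
Reagents that add atoms: none
Why: C-acylation of the β-keto ester dianion at its γ-carbon by the Weinreb amide, whose chelated tetrahedral adduct should prevent over-addition.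

Step 2
Reactants: 3
Product: 4 6-ethyl-4-hydroxy-5-methyl-2H-pyran-2-one
Conditions: DBU (1.5 equiv), toluene, 90 °C; then 1 M HCl
Reagents that add atoms: none
Why: Base-mediated lactonisation of a 3,5-dioxo ester, in which the enolate oxygen of the C5 ketone attacks the ester and methanol is expelled (standard 4-hydroxy-2-pyrone synthesis).

Step 3
Reactants: 5 methyl 2,4,6-trihydroxybenzoate
Product: 6 methyl 2,4-bis(benzyloxy)-6-hydroxybenzoate
Conditions: BnBr (2.05 equiv), K2CO3 (2.2 equiv), acetone, reflux
Reagents that add atoms: benzyl bromide BrCc1ccccc1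
Why: Williamson etherification, in which the hydroxyl hydrogen-bonded to the ester carbonyl is the least nucleophilic and should stay free, as is usual for 2,4,6-trihydroxyaryl carbonyl compounds.

Step 4
Reactants: 6
Product: 7 methyl 4,6-bis(benzyloxy)-3-formyl-2-hydroxybenzoate
Conditions: MgCl2 (2 equiv), Et3N (4 equiv), paraformaldehyde (6 equiv), MeCN, reflux; then 1 M HCl
Reagents that add atoms: paraformaldehyde (formaldehyde) C=O
Why: Ortho-selective formylation through the magnesium phenoxide–formaldehyde chelate (Casnati–Skattebøl formylation), which can reach only the single free ortho carbon and so places the future bridge carbon next to the future O1.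

Step 5
Reactants: 7
Product: 8 methyl 4,6-bis(benzyloxy)-2-hydroxy-3-(hydroxymethyl)benzoate
Conditions: NaBH4 (1.0 equiv), THF/MeOH 4:1, 0 °C
Reagents that add atoms: none
Why: Chemoselective borohydride reduction of the aldehyde in the presence of the methyl ester.

Step 6
Reactants: 8
Product: 9 methyl 5,7-bis(benzyloxy)-2,2-dimethyl-4H-1,3-benzodioxine-8-carboxylate
Conditions: 2,2-dimethoxypropane (5 equiv), PPTS (5 mol %), acetone, 25 °C
Reagents that add atoms: 2,2-dimethoxypropane COC(C)(C)OC
Why: Acid-catalysed transketalisation of the salicyl alcohol to its acetonide, a temporary ring that masks O1 together with the benzylic oxygen and removes both acidic protons before the enolate chemistry.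

Step 7
Reactants: 9; 10 tert-butyl acetate
Product: 11 tert-butyl 3-[5,7-bis(benzyloxy)-2,2-dimethyl-4H-1,3-benzodioxin-8-yl]-3-oxopropanoate
Conditions: LiN(iPr)2 (2.5 equiv), 10 (2.5 equiv), THF, −78 °C; then 9, −78 → 0 °C; aq. NH4Cl
Reagents that add atoms: none
Why: Crossed Claisen condensation, in which the lithium enolate of tert-butyl acetate displaces methoxide at the aryl ester and the product is shielded from further attack as its enolate.

Step 8
Reactants: 11; 12 benzaldehyde
Product: 13 tert-butyl 2-{[5,7-bis(benzyloxy)-2,2-dimethyl-4H-1,3-benzodioxin-8-yl]carbonyl}-3-phenylprop-2-enoate (E/Z mixture)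
Conditions: piperidine (10 mol %), AcOH (10 mol %), 4 Å molecular sieves, toluene, 25 → 50 °C
Reagents that add atoms: none
Why: Knoevenagel condensation of the active methylene with the aldehyde, in which the electrophilic alkylidene cannot cyclise prematurely because O1 is locked in the ketal.

Step 9
Reactants: 13; 4
Product: 18 (2S)-5,7-bis(benzyloxy)-8-[(6-ethyl-4-hydroxy-5-methyl-2-oxo-2H-pyran-3-yl)methyl]-2-phenyl-2,3-dihydro-4H-chromen-4-one, via ortho-quinone methide 14 (not isolated), via ring-open bridged phenol 15 (not isolated), via flavanone tert-butyl ester 16 (not isolated), via flavanone carboxylic acid 17 (not isolated)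
Conditions: 4 (1.2 equiv), 3,3'-bis(2,4,6-triisopropylphenyl)-1,1'-binaphthyl-2,2'-diyl hydrogen phosphate (TRIP, 10 mol %, using the enantiomer that gives the (2S)-flavanone), toluene, 0 → 25 °C; after full closure TsOH·H2O (1 equiv), 80 °C
Reagents that add atoms: none
Why: Proposed new method: the phosphoric acid ionises the ketal of 13 with loss of acetone to the ortho-quinone methide 14 (O1=C8a–C8=CH2, stabilised by the 5- and 7-benzyloxy groups), C3 of pyrone 4 adds to the methide carbon to give phenol 15, the O1–H released in that event adds to the benzylidene carbon of the alkylidene β-keto ester to give 16, and TsOH then removes the helper ester through acid 17 as 2-methylpropene and CO2. The closest known reaction types are the phosphoric acid-catalysed capture of in situ ortho-quinone methides by 1,3-dicarbonyl and 4-hydroxycoumarin nucleophiles, the thermal union of ortho-quinone methides with 4-hydroxy-2-pyrones, the amine–thiourea-catalysed enantioselective oxa-Michael closure of 2-hydroxyaryl alkylidene β-keto esters followed by acid decarboxylation, and the phosphoric acid-catalysed aza-Michael closure of 2'-aminochalcones; new are the merger of both events under one chiral Brønsted acid and the oxygen version of the acid-catalysed closure. Ring C closes in the 6-endo-trig mode (O1 onto C2) and no other ring is formed. C2 is set by the chiral phosphate, which is expected to hold O1–H on its P=O oxygen and the 1,3-dicarbonyl on its P–OH inside the triisopropylphenyl pocket so that one face of the benzylidene is open, while the C3 centre is erased by the decarboxylation. The step needs closure by O1 and not O5 (O5 and O7 are benzyl ethers and O1 is the only oxygen the ketal releases, which also fixes the bridge at C8), C- rather than O-alkylation of the pyrone (ionisation is reversible and the C3 adduct is the sink), and a catalyst that tolerates the acidic pyrone hydroxyl, which is why an acid and not an amine base is used.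

Step 10
Reactants: 18
Product: 19 (2S)-8-[(6-ethyl-4-hydroxy-5-methyl-2-oxo-2H-pyran-3-yl)methyl]-5,7-dihydroxy-2-phenyl-2,3-dihydro-4H-chromen-4-one
Conditions: H2 (1 atm), Pd/C (palladium on carbon, 10 wt %), EtOAc/MeOH, 25 °C
Reagents that add atoms: none
Why: Hydrogenolysis of the two aryl benzyl ethers under neutral conditions, which should leave the fully substituted pyrone, the hydrogen-bonded C4 ketone and the configuration at C2 untouched.

**Compound list**

1 | methyl 3-oxopentanoate | CCC(=O)CC(=O)OC | starting material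
2 | N-methoxy-N-methylpropanamide | CCC(=O)N(C)OC | starting material
3 | methyl 4-methyl-3,5-dioxoheptanoate | CCC(=O)C(C)C(=O)CC(=O)OC | intermediate
4 | 6-ethyl-4-hydroxy-5-methyl-2H-pyran-2-one | CCc1oc(=O)cc(O)c1C | intermediate
5 | methyl 2,4,6-trihydroxybenzoate | COC(=O)c1c(O)cc(O)cc1O | starting material
6 | methyl 2,4-bis(benzyloxy)-6-hydroxybenzoate | COC(=O)c1c(O)cc(OCc2ccccc2)cc1OCc1ccccc1 | intermediate
7 | methyl 4,6-bis(benzyloxy)-3-formyl-2-hydroxybenzoate | COC(=O)c1c(O)c(C=O)c(OCc2ccccc2)cc1OCc1ccccc1 | intermediate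
8 | methyl 4,6-bis(benzyloxy)-2-hydroxy-3-(hydroxymethyl)benzoate | COC(=O)c1c(O)c(CO)c(OCc2ccccc2)cc1OCc1ccccc1 | intermediate
9 | methyl 5,7-bis(benzyloxy)-2,2-dimethyl-4H-1,3-benzodioxine-8-carboxylate | COC(=O)c1c(OCc2ccccc2)cc(OCc2ccccc2)c2c1OC(C)(C)OC2 | intermediate
10 | tert-butyl acetate | CC(=O)OC(C)(C)C | starting material
11 | tert-butyl 3-[5,7-bis(benzyloxy)-2,2-dimethyl-4H-1,3-benzodioxin-8-yl]-3-oxopropanoate | CC(C)(C)OC(=O)CC(=O)c1c(OCc2ccccc2)cc(OCc2ccccc2)c2c1OC(C)(C)OC2 | intermediate
12 | benzaldehyde | O=Cc1ccccc1 | starting material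
13 | tert-butyl 2-{[5,7-bis(benzyloxy)-2,2-dimethyl-4H-1,3-benzodioxin-8-yl]carbonyl}-3-phenylprop-2-enoate (E/Z mixture) | CC(C)(C)OC(=O)C(=Cc1ccccc1)C(=O)c1c(OCc2ccccc2)cc(OCc2ccccc2)c2c1OC(C)(C)OC2 | intermediate
14 | tert-butyl 2-{[2,4-bis(benzyloxy)-5-methylidene-6-oxocyclohexa-1,3-dien-1-yl]carbonyl}-3-phenylprop-2-enoate (ortho-quinone methide, E/Z mixture) | C=C1C(=O)C(C(=O)C(=Cc2ccccc2)C(=O)OC(C)(C)C)=C(OCc2ccccc2)C=C1OCc1ccccc1 | intermediate
15 | tert-butyl 2-({4,6-bis(benzyloxy)-3-[(6-ethyl-4-hydroxy-5-methyl-2-oxo-2H-pyran-3-yl)methyl]-2-hydroxyphenyl}carbonyl)-3-phenylprop-2-enoate (E/Z mixture) | CCc1oc(=O)c(Cc2c(O)c(C(=O)C(=Cc3ccccc3)C(=O)OC(C)(C)C)c(OCc3ccccc3)cc2OCc2ccccc2)c(O)c1C | intermediate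
16 | tert-butyl (2S,3RS)-5,7-bis(benzyloxy)-8-[(6-ethyl-4-hydroxy-5-methyl-2-oxo-2H-pyran-3-yl)methyl]-4-oxo-2-phenyl-3,4-dihydro-2H-chromene-3-carboxylate | CCc1oc(=O)c(Cc2c(OCc3ccccc3)cc(OCc3ccccc3)c3c2O[C@H](c2ccccc2)C(C(=O)OC(C)(C)C)C3=O)c(O)c1C | intermediate
17 | (2S,3RS)-5,7-bis(benzyloxy)-8-[(6-ethyl-4-hydroxy-5-methyl-2-oxo-2H-pyran-3-yl)methyl]-4-oxo-2-phenyl-3,4-dihydro-2H-chromene-3-carboxylic acid | CCc1oc(=O)c(Cc2c(OCc3ccccc3)cc(OCc3ccccc3)c3c2O[C@H](c2ccccc2)C(C(=O)O)C3=O)c(O)c1C | intermediate
18 | (2S)-5,7-bis(benzyloxy)-8-[(6-ethyl-4-hydroxy-5-methyl-2-oxo-2H-pyran-3-yl)methyl]-2-phenyl-2,3-dihydro-4H-chromen-4-one | CCc1oc(=O)c(Cc2c(OCc3ccccc3)cc(OCc3ccccc3)c3c2O[C@H](c2ccccc2)CC3=O)c(O)c1C | intermediate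
19 | (2S)-8-[(6-ethyl-4-hydroxy-5-methyl-2-oxo-2H-pyran-3-yl)methyl]-5,7-dihydroxy-2-phenyl-2,3-dihydro-4H-chromen-4-one | CCc1oc(=O)c(Cc2c(O)cc(O)c3c2O[C@H](c2ccccc2)CC3=O)c(O)c1C | target

**Step count and risks**

Total steps: 10. Longest linear sequence: 8 (steps 3 to 10, from 5).

Steps most likely to fail:

1. Step 9 (the labelled step). The acid-catalysed ring closure may proceed with poor facial selectivity or be overtaken by a racemic background closure, and the quinone methide may oligomerise. The fallback uses known chemistry: it separates the two events and puts the stereo-determining closure under base catalysis before the acidic pyrone is present. From 13, aqueous acetic acid in THF at 25 °C removes the acetonide to give the free phenol tert-butyl 2-{[4,6-bis(benzyloxy)-2-hydroxy-3-(hydroxymethyl)phenyl]carbonyl}-3-phenylprop-2-enoate F1. A quinidine- or quinine-derived 3,5-bis(trifluoromethyl)phenyl thiourea (10 mol %, toluene, −25 °C) then closes ring C by the established enantioselective oxa-Michael addition to give tert-butyl (2S,3RS)-5,7-bis(benzyloxy)-8-(hydroxymethyl)-4-oxo-2-phenyl-3,4-dihydro-2H-chromene-3-carboxylate F2. TsOH·H2O and 4 in toluene at 25 °C ionise the C8 carbinol to the benzylic cation flanked by O1, O5 and O7, which alkylates pyrone C3. The route is rejoined at 16, which is decarboxylated to 18 on warming to 80 °C as in step 9.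

2. Step 7. Acyl substitution at the ester, which has two ortho substituents, may be too slow, so that the enolate is consumed by self-condensation. The fallback replaces substitution at the ester by addition to an aldehyde. From 9, LiAlH4 (THF, 0 °C) gives [5,7-bis(benzyloxy)-2,2-dimethyl-4H-1,3-benzodioxin-8-yl]methanol F3. MnO2 (CH2Cl2, 25 °C) gives 5,7-bis(benzyloxy)-2,2-dimethyl-4H-1,3-benzodioxine-8-carbaldehyde F4. The lithium enolate of 10 (THF, −78 °C) adds to give racemic tert-butyl 3-[5,7-bis(benzyloxy)-2,2-dimethyl-4H-1,3-benzodioxin-8-yl]-3-hydroxypropanoate F5, and Dess–Martin periodinane (CH2Cl2, NaHCO3) oxidises it to 11.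

3. Step 10. Hydrogenation may not stop at debenzylation (reduction of the pyrone or of the C4 carbonyl, hydrogenolysis of the benzylic C2–O1 bond). The fallback is a Lewis acid debenzylation without hydrogen: from 18, BCl3 with pentamethylbenzene as benzyl cation scavenger (CH2Cl2, −78 °C) should give 19 directly, with no new compound on the way.

**Further compounds**

F1 | step 9 | tert-butyl 2-{[4,6-bis(benzyloxy)-2-hydroxy-3-(hydroxymethyl)phenyl]carbonyl}-3-phenylprop-2-enoate (E/Z mixture) | CC(C)(C)OC(=O)C(=Cc1ccccc1)C(=O)c1c(O)c(CO)c(OCc2ccccc2)cc1OCc1ccccc1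
F2 | step 9 | tert-butyl (2S,3RS)-5,7-bis(benzyloxy)-8-(hydroxymethyl)-4-oxo-2-phenyl-3,4-dihydro-2H-chromene-3-carboxylate | OCc1c(OCc2ccccc2)cc(OCc2ccccc2)c2c1O[C@H](c1ccccc1)C(C(=O)OC(C)(C)C)C2=O
F3 | step 7 | [5,7-bis(benzyloxy)-2,2-dimethyl-4H-1,3-benzodioxin-8-yl]methanol | OCc1c(OCc2ccccc2)cc(OCc2ccccc2)c2c1OC(C)(C)OC2
F4 | step 7 | 5,7-bis(benzyloxy)-2,2-dimethyl-4H-1,3-benzodioxine-8-carbaldehyde | O=Cc1c(OCc2ccccc2)cc(OCc2ccccc2)c2c1OC(C)(C)OC2
F5 | step 7 | tert-butyl 3-[5,7-bis(benzyloxy)-2,2-dimethyl-4H-1,3-benzodioxin-8-yl]-3-hydroxypropanoate (racemic) | CC(C)(C)OC(=O)CC(O)c1c(OCc2ccccc2)cc(OCc2ccccc2)c2c1OC(C)(C)OC2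
F0 | step 10 | none | none
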